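(The readings were computed for an exercise.)

What share of its substrate is target after 14 h in the midnight flask, and what orders hold at the noon charge?

| flask | substrate | free catalyst | target | time |
|---|---|---|---|---|
| noon | 0.0800 M | 0.00640 M |  |  |
| winter | 0.0320 M | 0.00640 M |  |  |
| dawn | 0.0800 M | 0.00320 M |  |  |
| summer | 0.0800 M | 0.00640 M | 0.0400 M |  |
| midnight | 0.320 M | 0.00640 M |  | 14 h |

| noon run: time / h | noon run: [target] / M | winter run: time / h | winter run: [target] / M | dawn run: time / h | dawn run: [target] / M | summer run: time / h | summer run: [target] / M |
|---|---|---|---|---|---|---|---|
| 0.56 | 0.00182 | 0.56 | 7.8 × 10⁻⁴ | 0.56 | 7.4 × 10⁻⁴ | 0.56 | 0.04088 |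
| 0.96 | 0.00342 | 0.96 | 0.00171 | 0.96 | 0.00243 | 0.96 | 0.04205 |
| 1.6 | 0.00670 | 1.6 | 0.00241 | 1.6 | 0.00434 | 1.6 | 0.04443 |
| 2.8 | 0.01282 | 2.8 | 0.00540 | 2.8 | 0.00855 | 2.8 | 0.04902 |
| 4.8 | 0.02150 | 4.8 | 0.00925 | 4.8 | 0.01530 | 4.8 | 0.05567 |
| 8.2 | 0.03228 | 8.2 | 0.01276 | 8.2 | 0.02447 | 8.2 | 0.06161 |
| 14 | 0.04102 | 14 | 0.01643 | 14 | 0.03297 | 14 | 0.06516 |

(readings scatter by 2 × 10⁻⁴ M)

- the exponent of [free catalyst] in the starting rate at the charge of the noon run (at the point where two percent of the substrate have become target)
- the exponent of [substrate] in the starting rate at the charge of the noon run (at the point where two percent of the substrate have become target) (one fixed amount of target, the same in the runs compared)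
- target in the midnight run at 14 h, as a share of the substrate charged

- Overall: substrate -> target, with free catalyst as catalyst.
- Constant volume, constant temperature.
- An order is taken over about fifteen percent of the charge, up and down.

The nearest neighbour of the midnight flask is the noon run. It has the same catalyst charge, and the midnight flask holds 4.00 times its substrate. So we carry one quantity, the end share: c(target) at 14 h divided by the substrate charged, which is 51.3 % in the noon run.

The winter run, again with that catalyst charge but with less substrate, gives 51.3 %. One reading there carries a scatter of 0.625 % of its charge, so the two shares differ by less than that scatter.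

Why do the runs end there, well short of full conversion? The summer run is the noon recipe with 0.0400 M of target added, yet at 14 h it stands above the noon run by 0.0241 M, which is 60.3 % of the addition. Added target has not stayed target, so the end share is a balance of making and losing.

If both are pseudo-first-order at a fixed catalyst charge, the curves scale with the substrate charge and the share at a given time does not change. We therefore commit to 51.3 % for the midnight flask, or 0.164 M of target.

The forecast gives 48 %, with a range of 36 % to 54 %, and orders of 0.72 in free catalyst and 0.9 in substrate. Its yield lies below ours, and it says why: “Allowing for possible saturation at 0.32 M, I expect about 48%.”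

The midnight flask gives 51.0 %, which is 0.30 percentage points under the noon share, and the orders are 0.39 in free catalyst and 0.75 in substrate.

    2 active catalyst ⇌ catalyst dimer, settled at all times (5940 M⁻¹)
    active catalyst + substrate → target + active catalyst (120.2 M⁻¹ h⁻¹)
    target → decomposed product (0.03593 h⁻¹)
    free catalyst → active catalyst (0.9900 h⁻¹)

Without the loss of target to decomposed product the midnight run reaches 67.1 %, so that loss accounts for 33 % of what is missing from full conversion, and the rest is substrate still unturned at 14 h, 32.9 % of the charge in that run. Held against 51.0 %, this means that about 76.0 % of the target made in the midnight run survives to 14 h. That is more than the 60.3 % read for the target added to the summer run, which stood in its flask for the full 14 h.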